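**Plan**

Core numbering used below: C1 methyl-bearing bridgehead, C2 CH carrying the dienoyl group, C3 CH carrying the tetronic acid, C4 bridgehead CH, C5 C(OH)Me, C6 ketone, C7/C8 enol bridge (C8 acylated).
Retrosynthesis: the two acyl chains are cut first (dienyl–C(O) bond by thioester/boronic acid coupling, C8–acyl bond by C-acylation), leaving a bicyclo[2.2.2]octane-6,7-dione that carries a thioester on C2.
The core is then cut at C5–C6 and C2–C3 together: C6(=O)–C5(OH)Me is an acyloin (aldehyde + methyl ketone, benzoin retron) and C5 stands 1,5 to the C2 acyl carbon through C4–C3 (Michael retron), while C1 and C4 stay tied by the C7(=O)–C8H2 bridge, so both rings open to one acyclic keto aldehyde.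
Forward: a 2,3,5-trisubstituted furan (latent cis-enedione; its ring carbons become C5, C4, C8, C7) is loaded with the tetronate on the C3 side and with the quaternary C1 bearing a formyl and a thioester arm, then opened with singlet oxygen; base and a carbene fold the chain by Michael addition (ring C1–C2–C3–C4–C8–C7) and benzoin closure (C5–C6 bridge).
Stereochemistry: the tetronate carbon comes from (R)-lactic acid by self-regeneration of stereocentres, C1 from a nickel/BINAP α-arylation of α-methyl-γ-butyrolactone, and C2, C3, C4, C5 from the key step under control of C1.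

Key step: step 14

Assumption: the sense of induction of the Ni/BINAP α-arylation (step 7) is taken by analogy with simple aryl halides; if it proves opposite, (S)-BINAP is used.

Step 1
Reactants: 1 (R)-lactic acid; 2 pivalaldehyde
Product: 3 (2R,5R)-2-tert-butyl-5-methyl-1,3-dioxolan-4-one
Conditions: TsOH (cat.), pentane, reflux, water separator; crystallisation of the cis isomer
Reagents that add atoms: none
Why: Acid-catalysed acetalisation should give the cis-dioxolanone as the thermodynamically favoured, crystalline diastereomer, so the acetal carbon is set by the lactate stereocentre and stores its chirality for step 3.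

Step 2
Reactants: 4 (2-methylfuran-3-yl)methanol
Product: 5 3-(bromomethyl)-2-methylfuran
Conditions: PBr3, Et2O, 0 °C; used at once
Reagents that add atoms: phosphorus tribromide BrP(Br)Br
Why: Bromination of the primary heteroarylmethyl alcohol through its phosphite ester (SN2 displacement by bromide) should give the reactive furylmethyl bromide, and no stereocentre is involved.

Step 3
Reactants: 3 (2R,5R)-2-tert-butyl-5-methyl-1,3-dioxolan-4-one; 5 3-(bromomethyl)-2-methylfuran
Product: 6 (2R,5S)-2-tert-butyl-5-methyl-5-[(2-methylfuran-3-yl)methyl]-1,3-dioxolan-4-one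
Conditions: LiN(iPr)2, THF, −78 °C; then 5, −78 to −30 °C
Reagents that add atoms: none
Why: Alkylation of the dioxolanone lithium enolate (self-regeneration of stereocentres) should occur on the face trans to the tert-butyl group, so the furylmethyl group replaces the lactate hydrogen with retention and fixes the future quaternary tetronate carbon.

Step 4
Reactants: 6 (2R,5S)-2-tert-butyl-5-methyl-5-[(2-methylfuran-3-yl)methyl]-1,3-dioxolan-4-one; 7 ethyl propanoate
Product: 9 (5S)-4-hydroxy-3,5-dimethyl-5-[(2-methylfuran-3-yl)methyl]furan-2(5H)-one, via open-chain hydroxy keto ester 8 (not isolated)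
Conditions: LiN(iPr)2 and 7 (3 equiv each), THF, −78 °C; then 6, −78 to 0 °C; then 2 M HCl, rt
Reagents that add atoms: none
Why: Claisen-type acylation of the propanoate enolate by the activated dioxolanone carbonyl should expel pivalaldehyde, and the freed tertiary alkoxide lactonises onto the ethyl ester (Dieckmann-like tetronic acid synthesis from a dioxolanone) without touching the quaternary stereocentre.

Step 5
Reactants: 9 (5S)-4-hydroxy-3,5-dimethyl-5-[(2-methylfuran-3-yl)methyl]furan-2(5H)-one
Product: 10 (5S)-4-methoxy-3,5-dimethyl-5-[(2-methylfuran-3-yl)methyl]furan-2(5H)-one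
Conditions: Me3SiCHN2, MeOH–toluene, 0 °C to rt
Reagents that add atoms: (trimethylsilyl)diazomethane C[Si](C)(C)C=[N+]=[N-]
Why: O-Methylation of the vinylogous acid by the diazoalkane (proton transfer, then SN2 on the methyldiazonium ion) should mask the acidic enol as the methyl tetronate for the halogenation, strong-base and oxidation steps that follow.

Step 6
Reactants: 10 (5S)-4-methoxy-3,5-dimethyl-5-[(2-methylfuran-3-yl)methyl]furan-2(5H)-one
Product: 11 (5S)-5-[(5-bromo-2-methylfuran-3-yl)methyl]-4-methoxy-3,5-dimethylfuran-2(5H)-one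
Conditions: NBS, DMF, −20 to 0 °C, dark; used without storage
Reagents that add atoms: N-bromosuccinimide O=C1CCC(=O)N1Br
Why: Electrophilic aromatic bromination should occur at the only free α-position of the electron-rich furan, whereas the tetronate double bond is a deactivated, fully substituted vinylogous ester.

Step 7
Reactants: 11 (5S)-5-[(5-bromo-2-methylfuran-3-yl)methyl]-4-methoxy-3,5-dimethylfuran-2(5H)-one; 12 α-methyl-γ-butyrolactone (racemic)
Product: 13 (5S)-4-methoxy-3,5-dimethyl-5-({2-methyl-5-[(3R)-3-methyl-2-oxooxolan-3-yl]furan-3-yl}methyl)furan-2(5H)-one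
Conditions: Ni(cod)2 (10 mol%), (R)-BINAP (12 mol%), NaN(SiMe3)2, ZnBr2 (15 mol%), toluene–THF, 60 °C
Reagents that add atoms: none
Why: Enantioselective nickel-catalysed α-arylation of a lactone enolate (oxidative addition of the bromofuran to zerovalent nickel, enolate transmetalation, reductive elimination) should build the all-carbon quaternary centre C1, whose configuration is set by the BINAP-bound nickel enolate because the racemic lactone reacts through its planar enolate.

Step 8
Reactants: 13 (5S)-4-methoxy-3,5-dimethyl-5-({2-methyl-5-[(3R)-3-methyl-2-oxooxolan-3-yl]furan-3-yl}methyl)furan-2(5H)-one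
Product: 14 S-ethyl (2R)-4-hydroxy-2-(4-{[(2S)-3-methoxy-2,4-dimethyl-5-oxo-2,5-dihydrofuran-2-yl]methyl}-5-methylfuran-2-yl)-2-methylbutanethioate
Conditions: AlMe3, EtSH, CH2Cl2, 0 °C to rt; aq. potassium sodium tartrate; used at once
Reagents that add atoms: ethanethiol CCS
Why: Dimethylaluminium ethanethiolate should open the γ-lactone by acyl–oxygen cleavage to the thioester and the free primary alcohol, while the tetronate carbonyl (a vinylogous carbonate) is far less electrophilic and the quaternary centre cannot enolise.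

Step 9
Reactants: 14 S-ethyl (2R)-4-hydroxy-2-(4-{[(2S)-3-methoxy-2,4-dimethyl-5-oxo-2,5-dihydrofuran-2-yl]methyl}-5-methylfuran-2-yl)-2-methylbutanethioate
Product: 15 (3R)-4-(ethylsulfanyl)-3-(4-{[(2S)-3-methoxy-2,4-dimethyl-5-oxo-2,5-dihydrofuran-2-yl]methyl}-5-methylfuran-2-yl)-3-methyl-4-oxobutanoic acid
Conditions: TEMPO (20 mol%), PhI(OAc)2, MeCN–H2O, rt
Reagents that add atoms: water O
Why: Oxoammonium (TEMPO) oxidation should take the primary alcohol through the aldehyde hydrate to the carboxylic acid under conditions that leave the thioester and the furan intact.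

Step 10
Reactants: 15 (3R)-4-(ethylsulfanyl)-3-(4-{[(2S)-3-methoxy-2,4-dimethyl-5-oxo-2,5-dihydrofuran-2-yl]methyl}-5-methylfuran-2-yl)-3-methyl-4-oxobutanoic acid
Product: 16 (3R)-3-(4-{[(2S)-3-methoxy-2,4-dimethyl-5-oxo-2,5-dihydrofuran-2-yl]methyl}-5-methylfuran-2-yl)-3-methyl-4-oxobutanoic acid
Conditions: Et3SiH, Pd on carbon (10 wt%), acetone, rt
Reagents that add atoms: none
Why: Fukuyama reduction (insertion of palladium into the acyl–sulfur bond, hydride transfer from the silane, reductive elimination) should convert the hindered thioester into the aldehyde without over-reduction, and the quaternary α-carbon cannot epimerise.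

Step 11
Reactants: 16 (3R)-3-(4-{[(2S)-3-methoxy-2,4-dimethyl-5-oxo-2,5-dihydrofuran-2-yl]methyl}-5-methylfuran-2-yl)-3-methyl-4-oxobutanoic acid
Product: 17 S-ethyl (3R)-3-(4-{[(2S)-3-methoxy-2,4-dimethyl-5-oxo-2,5-dihydrofuran-2-yl]methyl}-5-methylfuran-2-yl)-3-methyl-4-oxobutanethioate
Conditions: EDC·HCl, DMAP (cat.), EtSH, CH2Cl2, 0 °C to rt
Reagents that add atoms: ethanethiol CCS
Why: Carbodiimide-mediated thioesterification (Steglich type) should install the thioester that serves first as the Michael donor and later as the acyl coupling partner, the neopentyl aldehyde giving at most a reversible hemithioacetal.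

Step 12
Reactants: 17 S-ethyl (3R)-3-(4-{[(2S)-3-methoxy-2,4-dimethyl-5-oxo-2,5-dihydrofuran-2-yl]methyl}-5-methylfuran-2-yl)-3-methyl-4-oxobutanethioate
Product: 18 S-ethyl (3R)-3-(4-{[(2S)-3-hydroxy-2,4-dimethyl-5-oxo-2,5-dihydrofuran-2-yl]methyl}-5-methylfuran-2-yl)-3-methyl-4-oxobutanethioate
Conditions: LiCl, DMF, 80 °C; then 1 M HCl
Reagents that add atoms: none
Why: Chloride should cleave the vinylogous methyl ester by SN2 attack at the methyl group (the tetronate is the leaving group), and the acid is unmasked here because in the key step its anion makes the ring oxygen a poor leaving group and so blocks a vinylogous β-elimination from the dienolate.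

Step 13
Reactants: 18 S-ethyl (3R)-3-(4-{[(2S)-3-hydroxy-2,4-dimethyl-5-oxo-2,5-dihydrofuran-2-yl]methyl}-5-methylfuran-2-yl)-3-methyl-4-oxobutanethioate
Product: 20 S-ethyl (3S,5Z)-3-formyl-6-{[(2S)-3-hydroxy-2,4-dimethyl-5-oxo-2,5-dihydrofuran-2-yl]methyl}-3-methyl-4,7-dioxooct-5-enethioate, via furan endoperoxide 19 (not isolated)
Conditions: O2, tetraphenylporphyrin (cat.), visible light, CH2Cl2, −78 °C; then Me2S, −78 °C to rt; used crude
Reagents that add atoms: dioxygen O=O
Why: [4+2] Cycloaddition of singlet oxygen to the furan and reduction of the endoperoxide by the sulfide should unveil the (Z)-2-ene-1,4-dione, so that the four furan carbons become the C5–C4–C8–C7 chain with both carbonyl groups in place, the furan reacting far faster than the enol or the thioester.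

Step 14
Reactants: 20 S-ethyl (3S,5Z)-3-formyl-6-{[(2S)-3-hydroxy-2,4-dimethyl-5-oxo-2,5-dihydrofuran-2-yl]methyl}-3-methyl-4,7-dioxooct-5-enethioate
Product: 23 S-ethyl (1R,2R,3S,4R,5S)-5-hydroxy-3-[(2S)-3-hydroxy-2,4-dimethyl-5-oxo-2,5-dihydrofuran-2-yl]-1,5-dimethyl-6,7-dioxobicyclo[2.2.2]octane-2-carbothioate, via deconjugated alkylidene isomer 21 (not isolated), via monocyclic Michael adduct 22 (not isolated)
Conditions: DBU (3 equiv), MeCN, 0 °C to rt until 20 is consumed; then 2-(pentafluorophenyl)-6,7-dihydro-5H-pyrrolo[2,1-c][1,2,4]triazol-2-ium tetrafluoroborate (20 mol%), 40 °C; pH 4 buffer work-up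
Reagents that add atoms: none
Why: Proposed new method: DBU (one equivalent rests on the tetronic acid, whose anion cannot leave by vinylogous β-elimination) equilibrates the (Z)-enedione 20 through its dienolate with the deconjugated alkylidene ketone 21, and the thioester enolate then adds to the enone β-carbon (future C3) to close the cyclohexanone 22; the triazolylidene released from the precatalyst adds to the non-enolisable aldehyde, and the resulting enaminol (acyl anion equivalent) attacks the acetyl carbonyl across the ring to give the tertiary α-ketol and the bicyclo[2.2.2]octane 23. The closest known reaction types are the base-mediated intramolecular Michael addition of ketone and thioester enolates to enones and the carbene-catalysed intramolecular crossed aldehyde–ketone benzoin reaction, also run as Michael–benzoin dominos; new here are the release of the acceptor from a 2-ene-1,4-dione in the same flask and the benzoin closure in a bridging mode. Ring closures: the first ring (C1–C2–C3–C4–C8–C7) forms 6-endo-trig at the C2–C3 bond, the second (C5–C6 bond) forms 6-exo-trig onto the carbonyl group between the 1,4-positions of the first ring in its boat form. Stereocentres: C3 should be set against the existing quaternary C1 in a chair transition state with the bulky tetronate equatorial and the formyl group (smaller than methyl) axial, C2 and C4 are epimerisable and should settle trans to the tetronate, which places the acetyl group cis to the formyl group as the bridge requires, and C5 should arise from the hydrogen-bonded benzoin transition state in which the azolium turns away from the C2 thioester so that the new hydroxyl faces the C2–C3 bridge. The step needs the Michael addition to precede acyl anion formation, which the late addition of the precatalyst secures (it also rules out a Stetter reaction at the enedione), and it needs the acyl anion to choose the acetyl group, which the ring sizes secure because the C7 ketone and the thioester could only give three- and four-membered rings.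

Step 15
Reactants: 23 S-ethyl (1R,2R,3S,4R,5S)-5-hydroxy-3-[(2S)-3-hydroxy-2,4-dimethyl-5-oxo-2,5-dihydrofuran-2-yl]-1,5-dimethyl-6,7-dioxobicyclo[2.2.2]octane-2-carbothioate; 24 (E)-hex-4-enoic acid
Product: 26 S-ethyl (1R,2R,3S,4S,5S)-8-[(4E)-hex-4-enoyl]-5,7-dihydroxy-3-[(2S)-3-hydroxy-2,4-dimethyl-5-oxo-2,5-dihydrofuran-2-yl]-1,5-dimethyl-6-oxobicyclo[2.2.2]oct-7-ene-2-carbothioate, via (E)-hex-4-enoyl chloride 25 (not isolated)
Conditions: 24, (COCl)2, DMF (cat.), CH2Cl2, rt, evaporation; 23, MgBr2·OEt2, i-Pr2NEt, CH2Cl2, 0 °C; then 25, 0 °C to rt; MeOH–aq. NaHCO3, then dilute HCl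
Reagents that add atoms: none
Why: Soft-enolisation C-acylation should work because magnesium chelated by the C6/C7 1,3-diketone acidifies the only enolisable ketone position (C8–H2), the amine forms the magnesium enolate, the acid chloride acylates it at carbon and the product is held as the chelated β-triketone, while any O-acyl tetronate or enol ester is cleaved in the methanolic work-up.

Step 16
Reactants: 27 (E)-but-2-enal; 28 bis(4,4,5,5-tetramethyl-1,3,2-dioxaborolan-2-yl)methane
Product: 30 (1E,3E)-penta-1,3-dien-1-ylboronic acid, via dienyl pinacol boronate 29 (not isolated)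
Conditions: lithium 2,2,6,6-tetramethylpiperidide, 28, THF, 0 °C; then 27, −78 °C to rt; then NaIO4, NH4OAc, acetone–H2O, rt; used fresh
Reagents that add atoms: water O
Why: Boron-Wittig olefination (1,2-addition of the α-boryl carbanion to the enal and syn elimination of the borate) should give the (E)-alkenyl boronate, and periodate removes pinacol so that the ester is hydrolysed to the boronic acid.

Step 17
Reactants: 26 S-ethyl (1R,2R,3S,4S,5S)-8-[(4E)-hex-4-enoyl]-5,7-dihydroxy-3-[(2S)-3-hydroxy-2,4-dimethyl-5-oxo-2,5-dihydrofuran-2-yl]-1,5-dimethyl-6-oxobicyclo[2.2.2]oct-7-ene-2-carbothioate; 30 (1E,3E)-penta-1,3-dien-1-ylboronic acid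
Product: 31 (1R,2R,3S,4S,5S)-2-[(2E,4E)-hexa-2,4-dienoyl]-8-[(4E)-hex-4-enoyl]-5,7-dihydroxy-3-[(2S)-3-hydroxy-2,4-dimethyl-5-oxo-2,5-dihydrofuran-2-yl]-1,5-dimethylbicyclo[2.2.2]oct-7-en-6-one (target CNP0539719.2)
Conditions: Pd2(dba)3 (5 mol%), tri(2-furyl)phosphine (20 mol%), Cu(O2CC4H3S) (copper thiophene-2-carboxylate, 3 equiv), THF, 50 °C, dark
Reagents that add atoms: none
Why: Liebeskind–Srogl coupling (oxidative addition of zerovalent palladium into the thioester C–S bond, copper-carboxylate-assisted transfer of the dienyl group from boron, reductive elimination) should give the dienyl ketone under base-free conditions that keep the (E,E)-geometry, the acidic enols and all stereocentres.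

**Compound list**

1 | (R)-lactic acid | C[C@@H](O)C(=O)O | starting material
2 | pivalaldehyde | CC(C)(C)C=O | starting material
3 | (2R,5R)-2-tert-butyl-5-methyl-1,3-dioxolan-4-one | C[C@H]1O[C@@H](C(C)(C)C)OC1=O | intermediate
4 | (2-methylfuran-3-yl)methanol | Cc1occc1CO | starting material
5 | 3-(bromomethyl)-2-methylfuran | Cc1occc1CBr | intermediate
6 | (2R,5S)-2-tert-butyl-5-methyl-5-[(2-methylfuran-3-yl)methyl]-1,3-dioxolan-4-one | C[C@@]1(Cc2ccoc2C)O[C@@H](C(C)(C)C)OC1=O | intermediate
7 | ethyl propanoate | CCOC(=O)CC | starting material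
8 | ethyl (4S)-4-hydroxy-2,4-dimethyl-5-(2-methylfuran-3-yl)-3-oxopentanoate (both C2 epimers) | CCOC(=O)C(C)C(=O)[C@@](C)(O)Cc1ccoc1C | intermediate
9 | (5S)-4-hydroxy-3,5-dimethyl-5-[(2-methylfuran-3-yl)methyl]furan-2(5H)-one | Cc1occc1C[C@]1(C)OC(=O)C(C)=C1O | intermediate
10 | (5S)-4-methoxy-3,5-dimethyl-5-[(2-methylfuran-3-yl)methyl]furan-2(5H)-one | Cc1occc1C[C@]1(C)OC(=O)C(C)=C1OC | intermediate
11 | (5S)-5-[(5-bromo-2-methylfuran-3-yl)methyl]-4-methoxy-3,5-dimethylfuran-2(5H)-one | Cc1oc(Br)cc1C[C@]1(C)OC(=O)C(C)=C1OC | intermediate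
12 | α-methyl-γ-butyrolactone (3-methyloxolan-2-one, racemic) | CC1CCOC1=O | starting material
13 | (5S)-4-methoxy-3,5-dimethyl-5-({2-methyl-5-[(3R)-3-methyl-2-oxooxolan-3-yl]furan-3-yl}methyl)furan-2(5H)-one | Cc1oc(cc1C[C@]1(C)OC(=O)C(C)=C1OC)[C@@]2(C)CCOC2=O | intermediate
14 | S-ethyl (2R)-4-hydroxy-2-(4-{[(2S)-3-methoxy-2,4-dimethyl-5-oxo-2,5-dihydrofuran-2-yl]methyl}-5-methylfuran-2-yl)-2-methylbutanethioate | Cc1oc(cc1C[C@]1(C)OC(=O)C(C)=C1OC)[C@@](C)(CCO)C(=O)SCC | intermediate
15 | (3R)-4-(ethylsulfanyl)-3-(4-{[(2S)-3-methoxy-2,4-dimethyl-5-oxo-2,5-dihydrofuran-2-yl]methyl}-5-methylfuran-2-yl)-3-methyl-4-oxobutanoic acid | Cc1oc(cc1C[C@]1(C)OC(=O)C(C)=C1OC)[C@@](C)(CC(=O)O)C(=O)SCC | intermediate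
16 | (3R)-3-(4-{[(2S)-3-methoxy-2,4-dimethyl-5-oxo-2,5-dihydrofuran-2-yl]methyl}-5-methylfuran-2-yl)-3-methyl-4-oxobutanoic acid | Cc1oc(cc1C[C@]1(C)OC(=O)C(C)=C1OC)[C@@](C)(CC(=O)O)C=O | intermediate
17 | S-ethyl (3R)-3-(4-{[(2S)-3-methoxy-2,4-dimethyl-5-oxo-2,5-dihydrofuran-2-yl]methyl}-5-methylfuran-2-yl)-3-methyl-4-oxobutanethioate | Cc1oc(cc1C[C@]1(C)OC(=O)C(C)=C1OC)[C@@](C)(CC(=O)SCC)C=O | intermediate
18 | S-ethyl (3R)-3-(4-{[(2S)-3-hydroxy-2,4-dimethyl-5-oxo-2,5-dihydrofuran-2-yl]methyl}-5-methylfuran-2-yl)-3-methyl-4-oxobutanethioate | Cc1oc(cc1C[C@]1(C)OC(=O)C(C)=C1O)[C@@](C)(CC(=O)SCC)C=O | intermediate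
19 | furan endoperoxide of 18: S-ethyl (3S)-3-(6-{[(2S)-3-hydroxy-2,4-dimethyl-5-oxo-2,5-dihydrofuran-2-yl]methyl}-1-methyl-2,3,7-trioxabicyclo[2.2.1]hept-5-en-4-yl)-3-methyl-4-oxobutanethioate (one of the two bridgehead diastereomers drawn; both lead to 20) | C[C@@]12OO[C@@](O1)(C=C2C[C@]3(C)OC(=O)C(C)=C3O)[C@@](C)(CC(=O)SCC)C=O | intermediate
20 | S-ethyl (3S,5Z)-3-formyl-6-{[(2S)-3-hydroxy-2,4-dimethyl-5-oxo-2,5-dihydrofuran-2-yl]methyl}-3-methyl-4,7-dioxooct-5-enethioate | CCSC(=O)C[C@@](C)(C=O)C(=O)/C=C(/C[C@]1(C)OC(=O)C(C)=C1O)C(C)=O | intermediate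
21 | S-ethyl (3S,6Z)-3-formyl-6-{[(2S)-3-hydroxy-2,4-dimethyl-5-oxo-2,5-dihydrofuran-2-yl]methylidene}-3-methyl-4,7-dioxooctanethioate (interconverts with its E isomer and with 20 through the dienolate) | CCSC(=O)C[C@@](C)(C=O)C(=O)C/C(=C/[C@]1(C)OC(=O)C(C)=C1O)C(C)=O | intermediate
22 | S-ethyl (1R,2S,5R,6S)-5-acetyl-2-formyl-6-[(2S)-3-hydroxy-2,4-dimethyl-5-oxo-2,5-dihydrofuran-2-yl]-2-methyl-3-oxocyclohexane-1-carbothioate (thioester, tetronate and acetyl all-trans; formyl cis to thioester and acetyl) | CCSC(=O)[C@@H]1[C@@H]([C@]2(C)OC(=O)C(C)=C2O)[C@H](C(C)=O)CC(=O)[C@]1(C)C=O | intermediate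
23 | S-ethyl (1R,2R,3S,4R,5S)-5-hydroxy-3-[(2S)-3-hydroxy-2,4-dimethyl-5-oxo-2,5-dihydrofuran-2-yl]-1,5-dimethyl-6,7-dioxobicyclo[2.2.2]octane-2-carbothioate | CCSC(=O)[C@@H]1[C@@H]([C@]2(C)OC(=O)C(C)=C2O)[C@H]2CC(=O)[C@]1(C)C(=O)[C@@]2(C)O | intermediate
24 | (E)-hex-4-enoic acid | C/C=C/CCC(=O)O | starting material
25 | (E)-hex-4-enoyl chloride | C/C=C/CCC(=O)Cl | intermediate
26 | S-ethyl (1R,2R,3S,4S,5S)-8-[(4E)-hex-4-enoyl]-5,7-dihydroxy-3-[(2S)-3-hydroxy-2,4-dimethyl-5-oxo-2,5-dihydrofuran-2-yl]-1,5-dimethyl-6-oxobicyclo[2.2.2]oct-7-ene-2-carbothioate | CCSC(=O)[C@@H]1[C@@H]([C@]2(C)OC(=O)C(C)=C2O)[C@H]2C(C(=O)CC/C=C/C)=C(O)[C@]1(C)C(=O)[C@@]2(C)O | intermediate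
27 | (E)-but-2-enal | C/C=C/C=O | starting material
28 | bis(4,4,5,5-tetramethyl-1,3,2-dioxaborolan-2-yl)methane | CC1(C)OB(CB2OC(C)(C)C(C)(C)O2)OC1(C)C | starting material
29 | 4,4,5,5-tetramethyl-2-[(1E,3E)-penta-1,3-dien-1-yl]-1,3,2-dioxaborolane | C/C=C/C=C/B1OC(C)(C)C(C)(C)O1 | intermediate
30 | (1E,3E)-penta-1,3-dien-1-ylboronic acid | C/C=C/C=C/B(O)O | intermediate
31 | (1R,2R,3S,4S,5S)-2-[(2E,4E)-hexa-2,4-dienoyl]-8-[(4E)-hex-4-enoyl]-5,7-dihydroxy-3-[(2S)-3-hydroxy-2,4-dimethyl-5-oxo-2,5-dihydrofuran-2-yl]-1,5-dimethylbicyclo[2.2.2]oct-7-en-6-one | C/C=C/C=C/C(=O)[C@@H]1[C@@H]([C@]2(C)OC(=O)C(C)=C2O)[C@H]2C(C(=O)CC/C=C/C)=C(O)[C@]1(C)C(=O)[C@@]2(C)O | target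

**Step count and risks**

Total steps: 17. Longest linear sequence: 15 steps (steps 1 or 2, then 3 to 15, then 17).

Steps most likely to fail:

1. Step 14 (Proposed new method). The dienolate may be diverted into aldol or elimination chemistry before the conjugate addition, the Michael addition may show poor facial selectivity at C3, or the formyl group may be lost by retro-Claisen cleavage when the carbene adds. Fallback with known chemistry, from 20 back to 23: the two bonds are made in separate operations. Soft enolisation of the thioester (MgBr2·OEt2, i-Pr2NEt, CH2Cl2) effects the intramolecular Michael addition and 22 is isolated. SmI2 (THF, MeOH, −78 °C) then joins the aldehyde and the acetyl group by intramolecular pinacol coupling to the bicyclic cis-5,6-diol F1. Oxidation of its secondary hydroxyl with 1,1,1-triacetoxy-1,1-dihydro-1,2-benziodoxol-3(1H)-one (DMP) returns to 23.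

2. Step 7. The heteroaryl bromide may inhibit the catalyst, enantioselectivity may be low, or the enolate may undergo Claisen condensation. Fallback, from 11 back to 16: C1 is built by organocatalysis instead. Pd-catalysed α-arylation of propanal (Pd(OAc)2, rac-BINAP, Cs2CO3, dioxane, 80 °C) gives the racemic 2-furylpropanal F2. A chiral primary amine–thiourea catalyst adds its enamine to nitroethylene to give the quaternary nitro aldehyde F3. Oxidative Nef reaction of the primary nitro group (NaNO2, AcOH, DMSO, 35 °C) gives the acid 16, where the route is rejoined.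

3. Step 15. Acylation may go to oxygen (enol ester, tetronate ester) or enolisation may occur at the thioester α-carbon. Fallback, from 23 back to 26: the side chain is brought in at the aldehyde oxidation level. LiN(SiMe3)2 (3.2 equiv, THF, −78 °C) forms the tetronate, the alkoxide and the C8 ketone enolate. Aldol addition to (E)-hex-4-enal gives the β-hydroxy ketone F4 (mixture at the two new centres). Oxidation with the same periodinane (DMP) gives 26.

**Further compounds**

F1 | step 14 | S-ethyl 5,6-dihydroxy-3-[(2S)-3-hydroxy-2,4-dimethyl-5-oxo-2,5-dihydrofuran-2-yl]-1,5-dimethyl-7-oxobicyclo[2.2.2]octane-2-carbothioate (cis-5,6-diol, otherwise configured as 23) | CCSC(=O)[C@@H]1[C@@H]([C@]2(C)OC(=O)C(C)=C2O)[C@H]2CC(=O)[C@]1(C)[C@@H](O)[C@@]2(C)O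
F2 | step 7 | 2-(4-{[(2S)-3-methoxy-2,4-dimethyl-5-oxo-2,5-dihydrofuran-2-yl]methyl}-5-methylfuran-2-yl)propanal (racemic at C2) | Cc1oc(cc1C[C@]1(C)OC(=O)C(C)=C1OC)C(C)C=O
F3 | step 7 | (2R)-2-(4-{[(2S)-3-methoxy-2,4-dimethyl-5-oxo-2,5-dihydrofuran-2-yl]methyl}-5-methylfuran-2-yl)-2-methyl-4-nitrobutanal | Cc1oc(cc1C[C@]1(C)OC(=O)C(C)=C1OC)[C@@](C)(CC[N+](=O)[O-])C=O
F4 | step 15 | S-ethyl 5-hydroxy-8-[(4E)-1-hydroxyhex-4-en-1-yl]-3-[(2S)-3-hydroxy-2,4-dimethyl-5-oxo-2,5-dihydrofuran-2-yl]-1,5-dimethyl-6,7-dioxobicyclo[2.2.2]octane-2-carbothioate (core configured as 23; mixture at C8 and the carbinol carbon) | CCSC(=O)[C@@H]1[C@@H]([C@]2(C)OC(=O)C(C)=C2O)[C@H]2C(C(O)CC/C=C/C)C(=O)[C@]1(C)C(=O)[C@@]2(C)O
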